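**Retrosynthetic overview**

1. Ring locants: C1 carries the exocyclic enal carbon Cα, C2/C3 are CH2, C4 is CHMe, C5 is quaternary, C6 is the CH with the three-carbon arm. Endgame: MnO2 oxidation ⇐ B-alkyl Suzuki union of C5-vinyl cyclohexane 29 with alkenyl iodide 13, which already holds the oxirane (directed epoxidation, step 6).
2. (Z)-Enal ⇐ methyl ester 27 ⇐ enol triflate 26 ⇐ regio- and geometry-defined enolate from dissolving-metal reduction of 1-acetylcyclohexene 24 ⇐ Diels–Alder adduct 20 (oxidation, double-bond migration).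
3. Ring disconnection: C4–C5 and C6–C1 in one [4+2] step; dienophile C5=C6 is the (E)-2-methyl-2-enal 16, diene C1–C4 is the (E,E)-silyloxy diene 19.
4. Enabling feature: C5 is quaternary with a methyl and a carbon branch next to the C6 methine, and C2/C3 are bare methylenes. So C5=C6 can be an α-methyl enal (formyl = first chain carbon) and C2–C3 the cycloaddition alkene, which is later moved to C1=C2 and used up in setting the exocyclic alkene.
5. Order of ring formation: oxirane (step 6, side-chain branch), then cyclohexane C1–C6 (step 10); no ring is closed afterwards.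

Key step: step 10

Remark on the chemistry (assumption): the sense of induction in steps 1 and 10 is taken from the accepted transition-state models of the two catalyst classes; the mirror-image catalyst would be used if the opposite sense were found.
Naming note: ring compounds use the locants above; β is the face of the C5 methyl group, α the opposite face.

**Side-chain branch**

Step 1
Reactants: 1 3-methylbut-2-enal; 2 allenylboronic acid pinacol ester
Product: 4 (S)-6-methylhept-5-en-1-yn-4-ol, via pinacol borate ester 3 (not isolated)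
Conditions: (S)-TRIP (10 mol%), 4 Å MS, toluene, 0 °C; aq. NaHCO3
Reagents that add atoms: none
Why: Chiral-phosphoric-acid-catalysed propargylation, in which the allenylboronate adds in an SE2' sense through a closed six-membered transition state, so only 1,2-addition occurs and the catalyst's face selection sets the (S)-carbinol of the later epoxy alcohol.

Step 2
Reactants: 4 (S)-6-methylhept-5-en-1-yn-4-ol
Product: 6 (S,E)-1-iodo-2,6-dimethylhepta-1,5-dien-4-ol, via alkenylalane 5 (not isolated)
Conditions: Me3Al (3 equiv), Cp2ZrCl2 (0.3 equiv), CH2Cl2, 0 °C to rt; I2, THF, −30 °C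
Reagents that add atoms: trimethylaluminium C[Al](C)C; iodine II
Why: Zirconium-catalysed carboalumination (syn addition, methyl to the internal alkyne carbon) and iodinolysis with retention give the (E)-alkenyl iodide, the hydroxyl being carried as its aluminium alkoxide.

Step 3
Reactants: 6 (S,E)-1-iodo-2,6-dimethylhepta-1,5-dien-4-ol; 7 (4-bromobut-1-yn-1-yl)trimethylsilane
Product: 9 (S,E)-6,10-dimethyl-1-(trimethylsilyl)undeca-5,9-dien-1-yn-8-ol, via alkylzinc bromide 8 (not isolated)
Conditions: 7, Zn, LiCl, THF, 50 °C; then 6, Pd(OAc)2 (2 mol%), SPhos (4 mol%), THF, rt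
Reagents that add atoms: none
Why: Negishi cross-coupling of a primary alkylzinc halide with the alkenyl iodide keeps the (E)-geometry, and alkylzinc halides couple faster than the free hydroxyl protonates them.

Step 4
Reactants: 9 (S,E)-6,10-dimethyl-1-(trimethylsilyl)undeca-5,9-dien-1-yn-8-ol
Product: 10 (S,E)-6,10-dimethylundeca-5,9-dien-1-yn-8-ol
Conditions: K2CO3, MeOH, rt
Reagents that add atoms: none
Why: Methoxide-mediated protodesilylation of the alkynylsilane leaves the allylic alcohol and both alkenes untouched.

Step 5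
Reactants: 10 (S,E)-6,10-dimethylundeca-5,9-dien-1-yn-8-ol
Product: 12 (S,1E,5E)-1-iodo-2,6,10-trimethylundeca-1,5,9-trien-8-ol, via alkenylalane 11 (not isolated)
Conditions: Me3Al (3 equiv), Cp2ZrCl2 (0.3 equiv), CH2Cl2, 0 °C to rt; I2, THF, −30 °C
Reagents that add atoms: trimethylaluminium C[Al](C)C; iodine II
Why: A second zirconium-catalysed carboalumination–iodination installs the second (E)-methyl-branched alkene and the alkenyl iodide for the fragment union.

Step 6
Reactants: 12 (S,1E,5E)-1-iodo-2,6,10-trimethylundeca-1,5,9-trien-8-ol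
Product: 13 (1S,3E,7E)-1-[(2R)-3,3-dimethyloxiran-2-yl]-8-iodo-3,7-dimethylocta-3,7-dien-1-ol
Conditions: Ti(OiPr)4 (0.2 equiv), tBuOOH, 4 Å MS, CH2Cl2, −20 °C
Reagents that add atoms: tert-butyl hydroperoxide CC(C)(C)OO
Why: Hydroxyl-directed epoxidation, in which A(1,3) strain with the cis-methyl group holds the carbinol hydrogen in the alkene plane so that oxygen is delivered syn to the hydroxyl; this should give the threo (S,R) epoxy alcohol and touch only the allylic double bond.

**Ring branch**

Step 7
Reactants: 14 4-[(tert-butyldimethylsilyl)oxy]butanal; 15 2-(triphenylphosphoranylidene)propanal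
Product: 16 (E)-6-[(tert-butyldimethylsilyl)oxy]-2-methylhex-2-enal
Conditions: toluene, 90 °C
Reagents that add atoms: none
Why: Wittig olefination with the stabilised formyl ylide gives the (E)-trisubstituted enal, the geometry that becomes the cis relation of the C5 methyl and the C6 arm.

Step 8
Reactants: 17 (2E,4E)-hexa-2,4-dienal
Product: 18 (3E,5E)-hepta-3,5-dien-2-ol (racemic)
Conditions: MeMgBr, THF, −78 °C; aq. NH4Cl
Reagents that add atoms: methylmagnesium bromide C[Mg]Br
Why: Grignard 1,2-addition gives the dienol, whose carbinol configuration is irrelevant because this carbon becomes the acetyl carbon in step 13.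

Step 9
Reactants: 18 (3E,5E)-hepta-3,5-dien-2-ol
Product: 19 triethyl[(3E,5E)-hepta-3,5-dien-2-yloxy]silane (racemic)
Conditions: Et3SiCl, imidazole, CH2Cl2, 0 °C
Reagents that add atoms: chlorotriethylsilane CC[Si](Cl)(CC)CC
Why: Imidazole-assisted silylation masks the carbinol as a triethylsilyl ether that can later be removed beside the primary tert-butyldimethylsilyl ether.

Step 10
Reactants: 16 (E)-6-[(tert-butyldimethylsilyl)oxy]-2-methylhex-2-enal; 19 triethyl[(3E,5E)-hepta-3,5-dien-2-yloxy]silane
Product: 20 1α-[1-(triethylsilyloxy)ethyl]-4α,5β-dimethyl-6β-[3-(tert-butyldimethylsilyloxy)propyl]cyclohex-2-ene-5α-carbaldehyde (both epimers at the silyloxyethyl carbon)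
Conditions: 19 (2 equiv), B-(o-tolyl)oxazaborolidine from (S)-α,α-diphenylprolinol activated with HNTf2 (20 mol%), CH2Cl2, −78 to −40 °C
Reagents that add atoms: none
Why: Normal-demand, concerted but asynchronous Diels–Alder reaction of the s-trans enal bound to the chiral cationic boron Lewis acid with the (E,E)-diene; the closest known type is the oxazaborolidinium-catalysed cycloaddition of α-substituted and α,β-disubstituted enals such as tiglic aldehyde with acyclic dienes. The cyclohexene C1–C6 is closed by intermolecular [4+2] cycloaddition, both σ-bonds (C4–C5 and C6–C1) forming suprafacially on each partner. C5 and C6 take their relation from the (E)-geometry of 16 (C5 methyl cis to the C6 arm); C4 is set by the (E)-propenyl terminus together with the endo-formyl transition state (C4 methyl cis to formyl, trans to the C5 methyl); the absolute configuration comes from the catalyst shielding one face of the bound enal. The step needs regio-, endo- and facial selectivity: methyl is the better donor and the smaller terminus, so the remote, silyloxyethyl-bearing C1 should bond to the β-carbon C6 and keep away from the carbon that becomes quaternary. Both enantiomers of 19 should give the same ring configuration and differ only at the carbinol carbon, which, like C1, is erased in step 13.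

Step 11
Reactants: 20 Diels–Alder adduct (5α-carbaldehyde)
Product: 21 1α-[1-(triethylsilyloxy)ethyl]-4α,5β-dimethyl-5α-vinyl-6β-[3-(tert-butyldimethylsilyloxy)propyl]cyclohex-2-ene (both carbinol epimers)
Conditions: Ph3PCH3Br, KN(SiMe3)2, THF, 0 °C to rt
Reagents that add atoms: methyltriphenylphosphonium bromide C[P+](c1ccccc1)(c1ccccc1)c1ccccc1.[Br-]
Why: Wittig methylenation of the non-enolisable aldehyde turns the activating formyl group into the C5 vinyl group that will carry the side chain, with no stereocentre able to epimerise.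

Step 12
Reactants: 21 C5-vinyl bis-silyl ether
Product: 22 1-[4α,5β-dimethyl-5α-vinyl-6β-[3-(tert-butyldimethylsilyloxy)propyl]cyclohex-2-en-1α-yl]ethanol (both carbinol epimers)
Conditions: PPTS (0.2 equiv), MeOH/CH2Cl2, 0 °C
Reagents that add atoms: none
Why: Acid-catalysed methanolysis removes the secondary triethylsilyl ether, which is far more labile than the primary tert-butyldimethylsilyl ether.

Step 13
Reactants: 22 secondary alcohol
Product: 24 1-acetyl-4α,5β-dimethyl-5α-vinyl-6β-[3-(tert-butyldimethylsilyloxy)propyl]cyclohex-1-ene, via β,γ-unsaturated ketone 23 (not isolated)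
Conditions: Dess–Martin periodinane, NaHCO3, CH2Cl2, rt; then DBU (0.3 equiv), rt
Reagents that add atoms: none
Why: Dess–Martin oxidation followed by base-mediated isomerisation through the dienolate moves the ring alkene into conjugation (C1=C2), so both carbinol epimers converge on one enone and C6 is not acidified.

Step 14
Reactants: 24 1-acetylcyclohexene
Product: 26 (Z)-1-[4α,5β-dimethyl-5α-vinyl-6β-[3-(tert-butyldimethylsilyloxy)propyl]cyclohexylidene]ethyl trifluoromethanesulfonate, via lithium enolate 25 (not isolated)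
Conditions: Li, NH3(l), THF, tBuOH (1 equiv), −78 °C; isoprene; −NH3; PhNTf2, THF, −78 to 0 °C; aq. NH4Cl
Reagents that add atoms: N-phenylbis(trifluoromethanesulfonimide) O=S(=O)(N(c1ccccc1)S(=O)(=O)C(F)(F)F)C(F)(F)F
Why: Dissolving-metal (Birch-type) reduction puts hydrogen on C2 and gives the regio-defined tetrasubstituted enolate, trapped on oxygen as the triflate; the enone should react from its s-trans conformer (acetyl methyl beside C2–H, carbonyl oxygen beside the substituted C6), which places the triflate cis to C6.

Step 15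
Reactants: 26 (Z)-enol triflate
Product: 27 methyl (Z)-2-[4α,5β-dimethyl-5α-vinyl-6β-[3-(tert-butyldimethylsilyloxy)propyl]cyclohexylidene]propanoate
Conditions: Pd(OAc)2 (5 mol%), dppp (6 mol%), CO (1 atm), MeOH, Et3N, DMF, 60 °C
Reagents that add atoms: carbon monoxide [C-]#[O+]; methanol CO
Why: Palladium-catalysed methoxycarbonylation of the enol triflate proceeds with retention of alkene geometry, and cyclisation onto the C5 vinyl group would need a bridgehead alkene and is not expected.

Step 16
Reactants: 27 methyl (Z)-enoate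
Product: 28 (Z)-2-[4α,5β-dimethyl-5α-vinyl-6β-[3-(tert-butyldimethylsilyloxy)propyl]cyclohexylidene]propan-1-ol
Conditions: iBu2AlH, CH2Cl2, −78 °C; aq. KNaC4H4O6 (potassium sodium tartrate)
Reagents that add atoms: none
Why: Hydride reduction of the conjugated ester gives the allylic alcohol, and doing it before the fragment union keeps aluminium hydride away from the epoxy alcohol.

Step 17
Reactants: 28 silyl-protected allylic alcohol
Product: 29 (Z)-2-[6β-(3-hydroxypropyl)-4α,5β-dimethyl-5α-vinylcyclohexylidene]propan-1-ol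
Conditions: Bu4NF, THF, 0 °C to rt
Reagents that add atoms: none
Why: Fluoride desilylation frees the primary alcohol now, so that the last step of the route can be a neutral oxidation.

Step 18
Reactants: 29 C5-vinyl diol; 13 epoxy-alcohol alkenyl iodide
Product: 31 triol (target with CH2OH in place of CHO), via B-alkyl-9-BBN 30 (not isolated)
Conditions: 9-BBN (3.5 equiv), THF, rt; then 13, Pd(dppf)Cl2 (5 mol%), AsPh3, K3PO4, DMF/THF/H2O, rt
Reagents that add atoms: none
Why: Anti-Markovnikov hydroboration of the only reactive alkene (the C5 vinyl group) and B-alkyl Suzuki–Miyaura coupling with the alkenyl iodide, which keeps the (E)-geometry and tolerates free hydroxyls and the epoxide under mild phosphate conditions.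

Step 19
Reactants: 31 triol
Product: 32 CNP0208461.1
Conditions: MnO2, CH2Cl2, rt
Reagents that add atoms: none
Why: MnO2 oxidises only the allylic primary alcohol and is not expected to isomerise the tetrasubstituted alkene or epimerise the γ-stereocentre C6.

**Compound list**

1 | 3-methylbut-2-enal | CC(C)=CC=O | starting material
2 | allenylboronic acid pinacol ester | C=C=CB1OC(C)(C)C(C)(C)O1 | starting material
3 | pinacol borate ester of 4 | C#CC[C@H](OB1OC(C)(C)C(C)(C)O1)C=C(C)C | intermediate
4 | (S)-6-methylhept-5-en-1-yn-4-ol | C#CC[C@H](O)C=C(C)C | intermediate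
5 | (E)-alkenyl(dimethyl)alane from 4, hydroxyl as dimethylaluminium alkoxide | C[Al](C)/C=C(\C)C[C@H](O[Al](C)C)C=C(C)C | intermediate
6 | (S,E)-1-iodo-2,6-dimethylhepta-1,5-dien-4-ol | I/C=C(\C)C[C@H](O)C=C(C)C | intermediate
7 | (4-bromobut-1-yn-1-yl)trimethylsilane | C[Si](C)(C)C#CCCBr | starting material
8 | [4-(trimethylsilyl)but-3-yn-1-yl]zinc bromide | C[Si](C)(C)C#CCC[Zn]Br | intermediate
9 | (S,E)-6,10-dimethyl-1-(trimethylsilyl)undeca-5,9-dien-1-yn-8-ol | C[Si](C)(C)C#CCC/C=C(\C)C[C@H](O)C=C(C)C | intermediate
10 | (S,E)-6,10-dimethylundeca-5,9-dien-1-yn-8-ol | C#CCC/C=C(\C)C[C@H](O)C=C(C)C | intermediate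
11 | (E)-alkenyl(dimethyl)alane from 10, hydroxyl as dimethylaluminium alkoxide | C[Al](C)/C=C(\C)CC/C=C(\C)C[C@H](O[Al](C)C)C=C(C)C | intermediate
12 | (S,1E,5E)-1-iodo-2,6,10-trimethylundeca-1,5,9-trien-8-ol | I/C=C(\C)CC/C=C(\C)C[C@H](O)C=C(C)C | intermediate
13 | (1S,3E,7E)-1-[(2R)-3,3-dimethyloxiran-2-yl]-8-iodo-3,7-dimethylocta-3,7-dien-1-ol | I/C=C(\C)CC/C=C(\C)C[C@H](O)[C@H]1OC1(C)C | intermediate
14 | 4-[(tert-butyldimethylsilyl)oxy]butanal | O=CCCCO[Si](C)(C)C(C)(C)C | starting material
15 | 2-(triphenylphosphoranylidene)propanal | CC(C=O)=P(c1ccccc1)(c1ccccc1)c1ccccc1 | starting material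
16 | (E)-6-[(tert-butyldimethylsilyl)oxy]-2-methylhex-2-enal | O=C/C(C)=C/CCCO[Si](C)(C)C(C)(C)C | intermediate
17 | (2E,4E)-hexa-2,4-dienal | C/C=C/C=C/C=O | starting material
18 | (3E,5E)-hepta-3,5-dien-2-ol, racemic | C/C=C/C=C/C(C)O | intermediate
19 | triethyl[(3E,5E)-hepta-3,5-dien-2-yloxy]silane, racemic | C/C=C/C=C/C(C)O[Si](CC)(CC)CC | intermediate
20 | Diels–Alder adduct: 1α-[1-(triethylsilyloxy)ethyl]-4α,5β-dimethyl-6β-[3-(TBSO)propyl]cyclohex-2-ene-5α-carbaldehyde, both epimers at the silyloxyethyl carbon | CC(O[Si](CC)(CC)CC)[C@H]1C=C[C@@H](C)[C@@](C)(C=O)[C@@H]1CCCO[Si](C)(C)C(C)(C)C | intermediate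
21 | 5α-vinyl analogue of 20, both carbinol epimers | CC(O[Si](CC)(CC)CC)[C@H]1C=C[C@@H](C)[C@@](C)(C=C)[C@@H]1CCCO[Si](C)(C)C(C)(C)C | intermediate
22 | 1-[4α,5β-dimethyl-5α-vinyl-6β-(3-TBSO-propyl)cyclohex-2-en-1α-yl]ethanol, both carbinol epimers | CC(O)[C@H]1C=C[C@@H](C)[C@@](C)(C=C)[C@@H]1CCCO[Si](C)(C)C(C)(C)C | intermediate
23 | 1α-acetyl-4α,5β-dimethyl-5α-vinyl-6β-(3-TBSO-propyl)cyclohex-2-ene | CC(=O)[C@H]1C=C[C@@H](C)[C@@](C)(C=C)[C@@H]1CCCO[Si](C)(C)C(C)(C)C | intermediate
24 | 1-acetyl-4α,5β-dimethyl-5α-vinyl-6β-(3-TBSO-propyl)cyclohex-1-ene | CC(=O)C1=CC[C@@H](C)[C@@](C)(C=C)[C@@H]1CCCO[Si](C)(C)C(C)(C)C | intermediate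
25 | lithium (Z)-enolate of the C2-reduced ketone (O cis to C6) | [Li+].C/C([O-])=C1\CC[C@@H](C)[C@@](C)(C=C)[C@@H]1CCCO[Si](C)(C)C(C)(C)C | intermediate
26 | (Z)-enol triflate (OTf cis to C6) | C/C(OS(=O)(=O)C(F)(F)F)=C1\CC[C@@H](C)[C@@](C)(C=C)[C@@H]1CCCO[Si](C)(C)C(C)(C)C | intermediate
27 | methyl (Z)-2-[4α,5β-dimethyl-5α-vinyl-6β-(3-TBSO-propyl)cyclohexylidene]propanoate | C/C(C(=O)OC)=C1\CC[C@@H](C)[C@@](C)(C=C)[C@@H]1CCCO[Si](C)(C)C(C)(C)C | intermediate
28 | (Z)-2-[4α,5β-dimethyl-5α-vinyl-6β-(3-TBSO-propyl)cyclohexylidene]propan-1-ol | C/C(CO)=C1\CC[C@@H](C)[C@@](C)(C=C)[C@@H]1CCCO[Si](C)(C)C(C)(C)C | intermediate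
29 | (Z)-2-[6β-(3-hydroxypropyl)-4α,5β-dimethyl-5α-vinylcyclohexylidene]propan-1-ol | C/C(CO)=C1\CC[C@@H](C)[C@@](C)(C=C)[C@@H]1CCCO | intermediate
30 | B-alkyl-9-BBN from 29, both hydroxyls as 9-BBN borinates | C/C(COB2C3CCCC2CCC3)=C1\CC[C@@H](C)[C@@](C)(CCB2C3CCCC2CCC3)[C@@H]1CCCOB1C2CCCC1CCC2 | intermediate
31 | triol: (2Z)-2-[(2S,3R,4R)-3-[(3E,7E,10S)-10-[(2R)-3,3-dimethyloxiran-2-yl]-10-hydroxy-4,8-dimethyldeca-3,7-dien-1-yl]-2-(3-hydroxypropyl)-3,4-dimethylcyclohexylidene]propan-1-ol | C/C(CO)=C1\CC[C@@H](C)[C@@](C)(CC/C=C(\C)CC/C=C(\C)C[C@H](O)[C@H]2OC2(C)C)[C@@H]1CCCO | intermediate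
32 | CNP0208461.1: (2Z)-2-[(2S,3R,4R)-3-[(3E,7E,10S)-10-[(2R)-3,3-dimethyloxiran-2-yl]-10-hydroxy-4,8-dimethyldeca-3,7-dien-1-yl]-2-(3-hydroxypropyl)-3,4-dimethylcyclohexylidene]propanal | C/C(C=O)=C1\CC[C@@H](C)[C@@](C)(CC/C=C(\C)CC/C=C(\C)C[C@H](O)[C@H]2OC2(C)C)[C@@H]1CCCO | target

**Step count and risks**

Total step count: 19. Longest linear sequence: 12 steps (17 to 32 through steps 8–19).

Steps most likely to fail:

Step 10. The congested trisubstituted enal may react slowly under the chiral cationic Lewis acid, which may also coordinate or ionise the dienyl silyl ether, so conversion, regiocontrol, endo selectivity and enantioselectivity could all erode. The fallback moves stereocontrol from the catalyst to a sacrificial carbinol centre on the diene. It sets out from 18: lipase-catalysed acylation (Amano lipase PS, vinyl acetate, hexane) should remove the (R)-enantiomer as its acetate and leave (S)-(3E,5E)-hepta-3,5-dien-2-ol F1, which is silylated to (S)-triethyl[(3E,5E)-hepta-3,5-dien-2-yloxy]silane F2. Cycloaddition of F2 with 16 under the achiral Lewis acid Me2AlCl (0.3 equiv, CH2Cl2, −78 °C) should take place on the diene face anti to the silyloxy group. The fallback comes back at 20 as its single (S)-carbinol epimer and continues unchanged.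

Step 14. Rotation about the C1–acyl bond at the radical-anion stage, reaction through the minor s-cis conformer, or over-reduction may give the enolate as a geometric mixture. The fallback replaces kinetic by thermodynamic control. It sets out from 24: the mixed triflates, 26 and the (E)-enol triflate F3, are carbonylated as in step 15 to 27 and the (E)-methyl ester F4; the esters are separated, and F4 is equilibrated by reversible thiyl-radical addition (PhSSPh cat., hν) toward the (Z)-ester, in which the flat ester group rather than the methyl faces the crowded C6 side, and is recycled. The fallback comes back at 27.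

Step 1. The β,β-disubstituted enal may add slowly and with incomplete facial discrimination, giving an alcohol of insufficient enantiomeric purity that would cost diastereomeric purity after step 18. The fallback is a resolution. It sets out from 1: Barbier propargylation (propargyl bromide, Zn, THF/aq. NH4Cl) gives racemic 6-methylhept-5-en-1-yn-4-ol F5, and lipase-catalysed acylation with vinyl acetate should remove the (R)-enantiomer as its acetate. The fallback comes back at 4.

**Further compounds**

F1 | step 10 | (S)-(3E,5E)-hepta-3,5-dien-2-ol | C[C@H](O)/C=C/C=C/C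
F2 | step 10 | (S)-triethyl[(3E,5E)-hepta-3,5-dien-2-yloxy]silane | C[C@H](O[Si](CC)(CC)CC)/C=C/C=C/C
F3 | step 14 | (E)-enol triflate, geometric isomer of 26 | C\C(OS(=O)(=O)C(F)(F)F)=C1\CC[C@@H](C)[C@@](C)(C=C)[C@@H]1CCCO[Si](C)(C)C(C)(C)C
F4 | step 14 | methyl (E)-enoate, geometric isomer of 27 | C\C(C(=O)OC)=C1\CC[C@@H](C)[C@@](C)(C=C)[C@@H]1CCCO[Si](C)(C)C(C)(C)C
F5 | step 1 | racemic 6-methylhept-5-en-1-yn-4-ol | C#CCC(O)C=C(C)C
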